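# Proposed total synthesis of (6S,7S,8R,11R)-6,11-bis(angeloyloxy)germacra-1(10)Z,4E-dien-12,8-olide

## The problem

The target is a (1(10)Z,4E)-germacradien-12,8-olide: a cyclodecadiene (C1–C10) with a Z trisubstituted alkene C1=C10 (methyl C14) and an E trisubstituted alkene C4=C5 (methyl C15), a γ-lactone (C8–O–C12(=O)–C11–C7) trans-fused across C7–C8, and angelate esters on the allylic secondary oxygen at C6 and on the tertiary oxygen at C11. Four contiguous stereocentres (6S, 7S, 8R, 11R) are required, and the quaternary C11 (methyl C13, oxygen, C12, C7) cannot be corrected by epimerisation, so it must come out of a C–C bond formation. C8 is the one centre that a catalyst can set on a simple chain; it can then direct the C6/C7 pair by face selection on a small ring that contains C8, after which C7 follows by inversion and C11 has to be induced by C7. The ten-membered ring is strained and flexible, so stereocontrol on the closed ring is unreliable, ring closure is the main risk, and both alkene geometries are best fixed before the ring exists. Several groups will not survive rough treatment: the angelates isomerise to tiglates with nucleophiles or base and are reduced by dissolving metals, the 1(10),4-diene cyclises across the ring in acid, and a free C6 alkoxide can attack C12 and move the lactone from O8 to O6. The enabling feature is that C11, with its methyl, its oxygen and the carbonyl C12, is a lactic acid unit esterified to O8, while C7 lies between two oxygen-bearing carbons. O6 can therefore be the oxygen of a C6–C7 epoxide, and the O8-bound lactate enolate can open that epoxide at C7, which makes the C7–C11 bond, the lactone ring, and the C7 and C11 centres in one step.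

## Retrosynthesis

**Angelates.** Target 33 is cut at both ester C–O bonds to diol 30 and angelic anhydride 32 (from two molecules of angelic acid 31). Every earlier position for the angelates would expose them to sulfinate, amide bases or sodium amalgam, so they go on last. The precursor loses ten carbons and two isomerisable alkenes. The forward step must acylate a hindered secondary and a tertiary α-hydroxy-lactone hydroxyl without a nucleophilic catalyst and without letting O6 attack C12.

**Ring.** Diol 30 comes from bis-silyl ether 29, and 29 from the macrocyclic sulfone 28, which is opened at C2–C3 to the bromo sulfone 27. C2–C3 is the only ring bond between two sp3 carbons that are both allylic and bear no stereocentre. A cut at either alkene would leave its geometry to a ten-ring closure. Cuts at C5–C6, C6–C7 or C8–C9 would create or endanger stereocentres during closure. Compound 27 is an open chain on a finished lactone that already holds all four stereocentres and both alkenes. The forward reaction is an SN2 alkylation of an α-sulfonyl allyl anion under dilution, followed by removal of the sulfone without allylic shift.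

**Side arms.** Compound 27 is traced through alcohol 26 and enal 25 to aldehyde 23 and the stabilised ylide 24, which is a cut of C4=C5 that delivers the E alkene with C3 and C15. Aldehyde 23 comes from alcohol 22 and trityl ether 21. The sulfone of 21 comes from bromide 20, alcohol 19 and the PMB ether 18. C5 stays a saturated CH2OTr carbon through 18, so that C6 is not allylic when the epoxide is opened. The sulfone is put in before the C3 bromide exists, so that no second electrophile competes.

**Lactone (key cut).** Compound 18 is the silyl ether of hydroxy lactone 17, and 17 is cut at C7–C11 to the epoxy lactate ester 16. The neighbouring cuts at C11–C13 or C11–O, meaning methylation or hydroxylation of a preformed lactone enolate, would set C11 in a separate step after C7. The chosen cut sets both together and makes the ring as well. Compound 16 has only an epoxide, one carbinol centre and a lactate centre that is lost in the enolate. The forward reaction must open the epoxide at C7 in the exo mode with inversion and select one enolate face.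

**Ester.** Compound 16 is cut at the ester C–O bond to epoxy alcohol 12 and the silylated lactic acid 15, made from ethyl (S)-lactate 13 through 14. Esterification retains C8, so the needed relation of O8 and the epoxide oxygen (erythro, with the epoxide anti to the C9 chain) must already be present in 12.

**Epoxy alcohol.** Compound 12 is the trityl ether of diol 11, the reduction product of epoxy lactone 10, which comes from butenolide 9. Tying O8 to C5 as a lactone turns the open-chain erythro problem into anti addition to a five-membered ring. It also makes C6=C7 electron-poor, so a nucleophilic oxidant leaves the C1=C10 alkene alone. The neighbouring option, hydroxyl-directed peracid epoxidation of the open Z-allylic alcohol, gives the threo isomer, would need inversion at C8, and would compete with the more electron-rich trisubstituted alkene.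

**Chain.** Butenolide 9 comes via 8 from the Z-enoate 7. Compound 7 is cut at C6=C7 (Z-selective Horner–Wadsworth–Emmons reaction with phosphonate 5) and at C8–O (proline-catalysed α-aminoxylation, via 6) to aldehyde 4. Aldehyde 4 is obtained from nerol 1 through ether 2 and epoxide 3. Nerol supplies C2, C1, C10, C14, C9, C8 and C7 with the Z alkene in place.

## Roads not taken

Alternative 1: Ring contraction by [2,3]-Wittig rearrangement.
- **Cut:** C6–C7 of the carbocycle, with O–C12 reconnected, giving the thirteen-membered diallylic ether A2.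
- **Forward key step:** n-C4H9Li lithiates C6 at low temperature. The [2,3] shift forms C6–C7, breaks O–C12, and gives cyclodecadienol A1 with a C7 vinyl group.
- **Merits:** The large ether ring is easy to close, and the contraction has no medium-ring entropy penalty. C6–OH and C7 arise together with both alkenes already in place.
- **Weak points:** A1 carries only a vinyl group at C7. C12 must be oxidised, the lactone closed, and C11 given its methyl and its oxygen by two enolate steps on a flexible ten-membered ring. C11 would then be set last, under the weakest control. Lithiation must choose C6 over C12, which is also allylic and α to oxygen. Absolute control must cross the ring from C8 alone.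
- **Comparison:** This road is better at making the ring. The chosen plan sets against it that all four stereocentres, including the quaternary C11, are fixed in open-chain material before a harder ring closure.

Alternative 2: Hydroboration and B-alkyl Suzuki–Miyaura closure at C3–C4.
- **Cut:** C3–C4, giving the seco iodide A4, a lactone with a C4 alkenyl iodide and a Z-1,3-diene ending in C2=C3.
- **Forward key step:** 9-BBN adds to the terminal alkene with boron on C3. PdCl2(dppf) and aqueous base couple the alkylborane with the iodide and close the ring to A3, which is identical with 29.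
- **Merits:** The C4=C5 geometry is locked in the iodide. No auxiliary has to be installed and removed, so 29 would be reached about three steps sooner. A4 could itself be made by the same lactate–epoxide cyclisation.
- **Weak points:** 9-BBN must select the terminal alkene of a conjugated diene without forming allylic boranes that scramble the Z alkene. The coupling has to form a ten-membered ring through a strained palladacycle. Aqueous base is applied to a lactone next to a silyl ether that, once lost, allows lactone migration. The E-iodoalkene beside C6 costs steps of its own.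
- **Comparison:** In step count this road is as good or better. The chosen plan sets against it a closure between two sp3 allylic carbons, the most flexible site of the ring, under anhydrous conditions.

Alternative 3: Intramolecular allylboration at C8–C9.
- **Cut:** C8–C9, giving the aldehyde boronate A6, a C8 aldehyde tethered to an α-substituted allyl pinacolboronate.
- **Forward key step:** C9 attacks the aldehyde through a six-membered chair. This forms C8–C9, shifts the alkene to C1=C10, and closes the ring to the cyclodecadienol ester A5.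
- **Merits:** Ring, C8 carbinol and Z alkene come from one closed transition state without base or high dilution. This is more convergent than taking the Z alkene from nerol.
- **Weak points:** The chair is embedded in a forming ten-membered ring, so ring strain decides the Z geometry and the C8 configuration, not the usual axial preference. The α-chiral allylboronate must be carried beside a masked aldehyde. A5 still needs lactonisation and two enolate steps at C11 on the ring.
- **Comparison:** If the closure behaved, ring building would be shorter. The chosen plan sets against it a catalyst-controlled C8, a Z alkene taken ready-made from nerol, and C11 formed together with C7.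

Key step: step 12

## Route

Remark on the chemistry: germacrane numbering is used throughout (C1–C10 ring, C11–C13 lactate unit, C14 on C10, C15 on C4). The sulfone-bearing C2 of 28 is expected as a mixture of epimers, which is carried on because that centre disappears in step 23.

Step 1
Reactants: 1 nerol
Product: 2 neryl 4-methoxybenzyl ether [1-({[(2Z)-3,7-dimethylocta-2,6-dien-1-yl]oxy}methyl)-4-methoxybenzene]
Conditions: NaH, PMBCl, Bu4NI (cat.), THF/DMF, 0 °C to rt
Reagents that add atoms: 4-methoxybenzyl chloride, COc1ccc(CCl)cc1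
Why: Williamson etherification of the primary allylic alkoxide. The PMB ether is chosen because DDQ can later remove it without touching trityl or silyl ethers.

Step 2
Reactants: 2 neryl PMB ether
Product: 3 rac-3-[(3Z)-5-[(4-methoxyphenyl)methoxy]-3-methylpent-3-en-1-yl]-2,2-dimethyloxirane
Conditions: mCPBA (1.05 equiv), NaHCO3, CH2Cl2, −20 to 0 °C
Reagents that add atoms: 3-chloroperoxybenzoic acid, OOC(=O)c1cccc(Cl)c1
Why: Prilezhaev epoxidation; the remote isopropylidene alkene is the more electron-rich because the other alkene is deactivated by its allylic ether oxygen. The new centre is lost in step 3, so its configuration does not matter.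

Step 3
Reactants: 3 epoxide
Product: 4 (4Z)-6-[(4-methoxyphenyl)methoxy]-4-methylhex-4-enal
Conditions: H5IO6, THF/H2O, 0 °C
Reagents that add atoms: none
Why: Periodic acid opens the epoxide to the glycol and cleaves it (Malaprade glycol cleavage) to the aldehyde and acetone. The PMB ether and the Z alkene are inert.

Step 4
Reactants: 4 aldehyde; 5 ethyl 2-(diphenoxyphosphoryl)acetate
Product: 7 ethyl (2Z,4R,6Z)-8-[(4-methoxyphenyl)methoxy]-6-methyl-4-[(phenylamino)oxy]octa-2,6-dienoate, via α-aminoxy aldehyde 6 (not isolated)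
Conditions: PhNO, L-proline (20 mol %), MeCN, −20 °C; then 5, NaI, DBU, THF, −40 to 0 °C
Reagents that add atoms: nitrosobenzene, O=Nc1ccccc1
Why: Proline-catalysed α-aminoxylation (enamine catalysis, O-selective nitroso aldol); with L-proline the hydrogen-bonded transition state should give the (R)-aldehyde 6, which sets C8. The labile aldehyde is olefinated in the same flask by a Z-selective Horner–Wadsworth–Emmons reaction of the diaryl phosphonoacetate under mild NaI/DBU conditions that should not enolise C8.

Step 5
Reactants: 7 aminoxy enoate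
Product: 9 (5R)-5-[(2Z)-4-[(4-methoxyphenyl)methoxy]-2-methylbut-2-en-1-yl]furan-2(5H)-one, via hydroxy enoate 8 (not isolated)
Conditions: CuSO4·5H2O (0.3 equiv), MeOH, 0 °C to rt; then PPTS (cat.), toluene, 40 °C
Reagents that add atoms: none
Why: Copper-sulfate-mediated N–O cleavage frees the C8 hydroxyl, and the Z geometry holds it next to the ester so that acid-catalysed lactonisation closes the butenolide. Any E-enoate from step 4 cannot lactonise and is separated here.

Step 6
Reactants: 9 butenolide
Product: 10 (1R,4R,5R)-4-[(2Z)-4-[(4-methoxyphenyl)methoxy]-2-methylbut-2-en-1-yl]-3,6-dioxabicyclo[3.1.0]hexan-2-one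
Conditions: NaOCl (aq), pyridine, 0 °C
Reagents that add atoms: sodium hypochlorite, [Na+].[O-]Cl
Why: Nucleophilic (Weitz–Scheffer type) epoxidation; hypochlorite adds to C7 anti to the adjacent C8 substituent and the enolate closes on oxygen, so the cis-epoxide lies anti to the C9 chain, which sets C6 and C7. The electron-rich C1=C10 alkene is not attacked by a nucleophilic oxidant.

Step 7
Reactants: 10 epoxy lactone
Product: 11 (1R,3Z)-1-[(2R,3S)-3-(hydroxymethyl)oxiran-2-yl]-5-[(4-methoxyphenyl)methoxy]-3-methylpent-3-en-1-ol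
Conditions: NaBH4, EtOH/THF, 0 °C
Reagents that add atoms: none
Why: Borohydride reduction of the lactone, which is activated by its α-oxygen, to the 1,4-diol. The epoxide is inert to NaBH4 at 0 °C, and a short reaction time limits Payne rearrangement.

Step 8
Reactants: 11 epoxy diol
Product: 12 (1R,3Z)-5-[(4-methoxyphenyl)methoxy]-3-methyl-1-[(2R,3S)-3-[(triphenylmethoxy)methyl]oxiran-2-yl]pent-3-en-1-ol
Conditions: TrCl, Et3N, DMAP (cat.), CH2Cl2, 0 °C to rt
Reagents that add atoms: trityl chloride, ClC(c1ccccc1)(c1ccccc1)c1ccccc1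
Why: Tritylation selects the primary hydroxyl on steric grounds. The trityl ether is base-stable, cannot migrate to a neighbouring alkoxide, and shields C6 in the key step.

Step 9
Reactants: 13 ethyl (S)-lactate
Product: 14 ethyl (2S)-2-[(tert-butyldimethylsilyl)oxy]propanoate
Conditions: TBSCl, imidazole, DMF, rt
Reagents that add atoms: tert-butyldimethylsilyl chloride, CC(C)(C)[Si](C)(C)Cl
Why: Standard silylation of a secondary alcohol. The tert-butyldimethylsilyl group is chosen as the common silyl group least prone to migrate in an enolate.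

Step 10
Reactants: 14 silyl lactate ester
Product: 15 (2S)-2-[(tert-butyldimethylsilyl)oxy]propanoic acid
Conditions: LiOH·H2O, THF/H2O, 0 °C; then dilute HCl to pH 4
Reagents that add atoms: lithium hydroxide, [Li+].[OH-]
Why: Saponification of the ethyl ester. Any loss of configuration at this centre is harmless because it becomes the enolate carbon in step 12.

Step 11
Reactants: 12 trityl epoxy alcohol; 15 silyl lactic acid
Product: 16 (1R,3Z)-5-[(4-methoxyphenyl)methoxy]-3-methyl-1-[(2R,3S)-3-[(triphenylmethoxy)methyl]oxiran-2-yl]pent-3-en-1-yl (2S)-2-[(tert-butyldimethylsilyl)oxy]propanoate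
Conditions: DCC, DMAP (cat.), CH2Cl2, 0 °C to rt
Reagents that add atoms: none
Why: Steglich esterification at the acyl carbon, so C8 is retained. The erythro relation of O8 and the epoxide already matches the target and no inversion is needed.

Step 12
Reactants: 16 epoxy lactate ester
Product: 17 (3R,4R,5R)-3-[(tert-butyldimethylsilyl)oxy]-4-[(1R)-1-hydroxy-2-(triphenylmethoxy)ethyl]-5-[(2Z)-4-[(4-methoxyphenyl)methoxy]-2-methylbut-2-en-1-yl]-3-methyloxolan-2-one
Conditions: LiN(SiMe3)2 (1.3 equiv), THF, −78 to 0 °C; then AcOH, −78 °C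
Reagents that add atoms: none
Why: LiN(SiMe3)2 removes the α-proton of the silyloxy propionate, and the lithium enolate attacks C7 of the neighbouring epoxide from the side opposite the C7–O bond; this is an intramolecular SN2 opening of an epoxide by an ester enolate, the closest known type being the base-induced cyclisation of esters of 2,3-epoxy alcohols and of epoxy nitriles. The ring C11–C12–O8–C8–C7 closes in the 5-exo-tet mode; the 6-endo path to C6 needs a longer reach and meets the neopentyl-like CH2OTr group, and C-alkylation is expected over O-alkylation for a lithium ester enolate with an epoxide. C7 is set by inversion: because the epoxide oxygen of 16 is anti to the C9 chain, the C6–C7 bond ends up trans to that chain, which gives the trans lactone. C11 is set by the enolate face: with lithium bridging the enolate and silyloxy oxygens the enolate geometry is fixed, and the transition state that turns the C13 methyl toward H7 and the flat chelate toward the C6 branch should be the lower one, leaving the silyloxy group cis to C6 (11R). C6 and C8 are spectators, and C6 appears as the lithium alkoxide. The step needs attack at C7 and not C6 and one enolate face, which ring size and chelation should secure; the configuration of the lactate centre in 16 is irrelevant. The mixture is quenched cold with AcOH so that the C6 alkoxide neither attacks C12 (shift to the 12,6-olide) nor takes the silyl group from O11.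

Step 13
Reactants: 17 hydroxy lactone
Product: 18 (3R,4S,5R)-3-[(tert-butyldimethylsilyl)oxy]-4-[(1R)-1-[(tert-butyldimethylsilyl)oxy]-2-(triphenylmethoxy)ethyl]-5-[(2Z)-4-[(4-methoxyphenyl)methoxy]-2-methylbut-2-en-1-yl]-3-methyloxolan-2-one
Conditions: TBSOTf, 2,6-lutidine, CH2Cl2, −78 to 0 °C
Reagents that add atoms: tert-butyldimethylsilyl trifluoromethanesulfonate, CC(C)(C)[Si](C)(C)OS(=O)(=O)C(F)(F)F
Why: Silyl triflate silylation of the hindered secondary hydroxyl. Because O6 and O11 then carry the same group, any product of silyl shift from O11 to O6 in step 12 is silylated at the tertiary hydroxyl and converges on 18.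

Step 14
Reactants: 18 bis-silyl lactone
Product: 19 (3R,4S,5R)-3-[(tert-butyldimethylsilyl)oxy]-4-[(1R)-1-[(tert-butyldimethylsilyl)oxy]-2-(triphenylmethoxy)ethyl]-5-[(2Z)-4-hydroxy-2-methylbut-2-en-1-yl]-3-methyloxolan-2-one
Conditions: DDQ, CH2Cl2/pH 7 buffer, 0 °C
Reagents that add atoms: none
Why: Oxidative cleavage of the PMB ether (hydride abstraction by DDQ, hydrolysis of the oxocarbenium ion). Trityl and silyl ethers and the lactone are inert.

Step 15
Reactants: 19 allylic alcohol
Product: 20 (3R,4S,5R)-5-[(2Z)-4-bromo-2-methylbut-2-en-1-yl]-3-[(tert-butyldimethylsilyl)oxy]-4-[(1R)-1-[(tert-butyldimethylsilyl)oxy]-2-(triphenylmethoxy)ethyl]-3-methyloxolan-2-one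
Conditions: CBr4, PPh3, CH2Cl2, −20 °C
Reagents that add atoms: carbon tetrabromide, BrC(Br)(Br)Br
Why: Appel bromination; SN2 at the primary allylic carbon at low temperature keeps the Z geometry.

Step 16
Reactants: 20 allylic bromide
Product: 21 (3R,4S,5R)-5-[(2Z)-4-(benzenesulfonyl)-2-methylbut-2-en-1-yl]-3-[(tert-butyldimethylsilyl)oxy]-4-[(1R)-1-[(tert-butyldimethylsilyl)oxy]-2-(triphenylmethoxy)ethyl]-3-methyloxolan-2-one
Conditions: PhSO2Na, DMF, 0 °C to rt
Reagents that add atoms: sodium benzenesulfinate, [Na+].[O-]S(=O)c1ccccc1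
Why: S-alkylation of the sulfinate by the primary allylic bromide (SN2) gives the allylic sulfone. The sulfone is installed only now because it would be deprotonated before the ester in step 12.

Step 17
Reactants: 21 trityl sulfone
Product: 22 (3R,4S,5R)-5-[(2Z)-4-(benzenesulfonyl)-2-methylbut-2-en-1-yl]-3-[(tert-butyldimethylsilyl)oxy]-4-[(1R)-1-[(tert-butyldimethylsilyl)oxy]-2-hydroxyethyl]-3-methyloxolan-2-one
Conditions: TsOH·H2O (cat.), MeOH/CH2Cl2, 0 °C
Reagents that add atoms: none
Why: Acid-catalysed solvolysis of the trityl ether through the trityl cation, trapped by methanol. It is far faster than cleavage of the secondary and tertiary silyl ethers.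

Step 18
Reactants: 22 primary alcohol
Product: 23 (3R,4S,5R)-5-[(2Z)-4-(benzenesulfonyl)-2-methylbut-2-en-1-yl]-3-[(tert-butyldimethylsilyl)oxy]-4-[(1R)-1-[(tert-butyldimethylsilyl)oxy]-2-oxoethyl]-3-methyloxolan-2-one
Conditions: Dess–Martin periodinane, NaHCO3, CH2Cl2, 0 °C to rt
Reagents that add atoms: none
Why: Dess–Martin oxidation under buffered, non-basic conditions, which should not epimerise the α-silyloxy aldehyde at C6.

Step 19
Reactants: 23 aldehyde; 24 2-(triphenylphosphoranylidene)propanal
Product: 25 (3R,4S,5R)-5-[(2Z)-4-(benzenesulfonyl)-2-methylbut-2-en-1-yl]-3-[(tert-butyldimethylsilyl)oxy]-4-[(1S,2E)-1-[(tert-butyldimethylsilyl)oxy]-3-methyl-4-oxobut-2-en-1-yl]-3-methyloxolan-2-one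
Conditions: toluene, 80 °C
Reagents that add atoms: none
Why: Wittig reaction of a stabilised formyl ylide, which gives the (E)-2-methyl enal and so sets the C4=C5 geometry. The ylide is not basic enough to deprotonate the sulfone or epimerise C6.

Step 20
Reactants: 25 enal
Product: 26 (3R,4S,5R)-5-[(2Z)-4-(benzenesulfonyl)-2-methylbut-2-en-1-yl]-3-[(tert-butyldimethylsilyl)oxy]-4-[(1S,2E)-1-[(tert-butyldimethylsilyl)oxy]-4-hydroxy-3-methylbut-2-en-1-yl]-3-methyloxolan-2-one
Conditions: NaBH4, CeCl3·7H2O, MeOH, −40 °C
Reagents that add atoms: none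
Why: Luche 1,2-reduction of the enal. The hindered lactone is not reduced at this temperature.

Step 21
Reactants: 26 allylic alcohol
Product: 27 (3R,4S,5R)-5-[(2Z)-4-(benzenesulfonyl)-2-methylbut-2-en-1-yl]-4-[(1S,2E)-4-bromo-1-[(tert-butyldimethylsilyl)oxy]-3-methylbut-2-en-1-yl]-3-[(tert-butyldimethylsilyl)oxy]-3-methyloxolan-2-one
Conditions: CBr4, PPh3, CH2Cl2, −20 °C
Reagents that add atoms: carbon tetrabromide, BrC(Br)(Br)Br
Why: Appel bromination of the primary allylic alcohol with retention of the E geometry.

Step 22
Reactants: 27 bromo sulfone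
Product: 28 (6S,7S,8R,11R)-2-(benzenesulfonyl)-6,11-bis[(tert-butyldimethylsilyl)oxy]germacra-1(10)Z,4E-dien-12,8-olide (mixture of C2 epimers)
Conditions: NaN(SiMe3)2 (1.2 equiv), THF, 0.002 M (27 added over 6 h), −78 to −20 °C
Reagents that add atoms: none
Why: Intramolecular alkylation of the α-sulfonyl allyl anion by the primary allylic bromide (SN2 at C3, bond C2–C3), the ring closure of this type used for germacrane and cembrane rings. Sulfonyl allyl anions alkylate at the α carbon and keep the alkene geometry; the hindered lactone carbonyl next to the quaternary C11 should not compete.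

Step 23
Reactants: 28 macrocyclic sulfone
Product: 29 (6S,7S,8R,11R)-6,11-bis[(tert-butyldimethylsilyl)oxy]germacra-1(10)Z,4E-dien-12,8-olide
Conditions: 6% Na/Hg, Na2HPO4, THF/MeOH, −20 °C
Reagents that add atoms: none
Why: Reductive desulfonylation by electron transfer and loss of sulfinate. Protonation of the allyl anion at its less substituted end (C2) should restore the trisubstituted C1=C10 alkene; the phosphate buffer protects the lactone.

Step 24
Reactants: 29 bis-silyl germacradienolide
Product: 30 (6S,7R,8R,11R)-6,11-dihydroxygermacra-1(10)Z,4E-dien-12,8-olide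
Conditions: Bu4NF, AcOH (1:1), THF, 0 °C to rt
Reagents that add atoms: none
Why: Fluoride-mediated desilylation; the tertiary silyl ether is activated by the adjacent carbonyl. The AcOH buffer keeps O6 protonated so that it does not attack C12, and avoids the acid that would cyclise the diene.

Step 25
Reactants: 31 angelic acid (two molecules)
Product: 32 angelic anhydride [(2Z)-2-methylbut-2-enoic anhydride]
Conditions: DCC (0.5 equiv relative to 31), CH2Cl2, 0 °C to rt
Reagents that add atoms: angelic acid (the second molecule of 31), C/C=C(/C)C(=O)O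
Why: Carbodiimide dehydration of two molecules of acid: one is activated as the O-acylisourea and is acylated by the carboxylate of the second, which supplies the other acyl group. No nucleophilic catalyst is present, so the Z alkene should not isomerise.

Step 26
Reactants: 30 diol; 32 angelic anhydride
Product: 33 (6S,7S,8R,11R)-6,11-bis{[(2Z)-2-methylbut-2-enoyl]oxy}germacra-1(10)Z,4E-dien-12,8-olide (target)
Conditions: 32 (4 equiv), LiN(SiMe3)2 (2.5 equiv) added last, THF, −78 to −20 °C
Reagents that add atoms: angelic anhydride (a second molecule of 32, one acyl group per hydroxyl), C/C=C(/C)C(=O)OC(=O)/C(C)=C\C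
Why: Acylation of lithium alkoxides by the anhydride, the method suited to hindered and tertiary hydroxyls that avoids the nucleophilic catalysts which turn angelates into tiglates. The base is added to diol and excess anhydride together so that each alkoxide is trapped as it forms, before O6 can attack C12.

## Compound list

1 | nerol, (2Z)-3,7-dimethylocta-2,6-dien-1-ol | CC(C)=CCC/C(C)=C\CO | starting material
2 | 1-({[(2Z)-3,7-dimethylocta-2,6-dien-1-yl]oxy}methyl)-4-methoxybenzene | CC(C)=CCC/C(C)=C\COCc1ccc(OC)cc1 | intermediate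
3 | rac-3-[(3Z)-5-[(4-methoxyphenyl)methoxy]-3-methylpent-3-en-1-yl]-2,2-dimethyloxirane | CC1(C)OC1CC/C(C)=C\COCc1ccc(OC)cc1 | intermediate
4 | (4Z)-6-[(4-methoxyphenyl)methoxy]-4-methylhex-4-enal | O=CCC/C(C)=C\COCc1ccc(OC)cc1 | intermediate
5 | ethyl 2-(diphenoxyphosphoryl)acetate | CCOC(=O)CP(=O)(Oc1ccccc1)Oc1ccccc1 | starting material
6 | (2R,4Z)-6-[(4-methoxyphenyl)methoxy]-4-methyl-2-[(phenylamino)oxy]hex-4-enal | O=C[C@H](ONc1ccccc1)C/C(C)=C\COCc1ccc(OC)cc1 | intermediate (not isolated)
7 | ethyl (2Z,4R,6Z)-8-[(4-methoxyphenyl)methoxy]-6-methyl-4-[(phenylamino)oxy]octa-2,6-dienoate | CCOC(=O)/C=C\[C@H](ONc1ccccc1)C/C(C)=C\COCc1ccc(OC)cc1 | intermediate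
8 | ethyl (2Z,4R,6Z)-4-hydroxy-8-[(4-methoxyphenyl)methoxy]-6-methylocta-2,6-dienoate | CCOC(=O)/C=C\[C@H](O)C/C(C)=C\COCc1ccc(OC)cc1 | intermediate (not isolated)
9 | (5R)-5-[(2Z)-4-[(4-methoxyphenyl)methoxy]-2-methylbut-2-en-1-yl]furan-2(5H)-one | O=C1C=C[C@@H](C/C(C)=C\COCc2ccc(OC)cc2)O1 | intermediate
10 | (1R,4R,5R)-4-[(2Z)-4-[(4-methoxyphenyl)methoxy]-2-methylbut-2-en-1-yl]-3,6-dioxabicyclo[3.1.0]hexan-2-one | O=C1O[C@H](C/C(C)=C\COCc2ccc(OC)cc2)[C@H]2O[C@@H]12 | intermediate
11 | (1R,3Z)-1-[(2R,3S)-3-(hydroxymethyl)oxiran-2-yl]-5-[(4-methoxyphenyl)methoxy]-3-methylpent-3-en-1-ol | O[C@H](C/C(C)=C\COCc1ccc(OC)cc1)[C@H]1O[C@H]1CO | intermediate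
12 | (1R,3Z)-5-[(4-methoxyphenyl)methoxy]-3-methyl-1-[(2R,3S)-3-[(triphenylmethoxy)methyl]oxiran-2-yl]pent-3-en-1-ol | O[C@H](C/C(C)=C\COCc1ccc(OC)cc1)[C@H]1O[C@H]1COC(c1ccccc1)(c1ccccc1)c1ccccc1 | intermediate
13 | ethyl (2S)-2-hydroxypropanoate, ethyl (S)-lactate | CCOC(=O)[C@H](C)O | starting material
14 | ethyl (2S)-2-[(tert-butyldimethylsilyl)oxy]propanoate | CCOC(=O)[C@H](C)O[Si](C)(C)C(C)(C)C | intermediate
15 | (2S)-2-[(tert-butyldimethylsilyl)oxy]propanoic acid | OC(=O)[C@H](C)O[Si](C)(C)C(C)(C)C | intermediate
16 | (1R,3Z)-5-[(4-methoxyphenyl)methoxy]-3-methyl-1-[(2R,3S)-3-[(triphenylmethoxy)methyl]oxiran-2-yl]pent-3-en-1-yl (2S)-2-[(tert-butyldimethylsilyl)oxy]propanoate | C[C@H](O[Si](C)(C)C(C)(C)C)C(=O)O[C@H](C/C(C)=C\COCc1ccc(OC)cc1)[C@H]1O[C@H]1COC(c1ccccc1)(c1ccccc1)c1ccccc1 | intermediate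
17 | (3R,4R,5R)-3-[(tert-butyldimethylsilyl)oxy]-4-[(1R)-1-hydroxy-2-(triphenylmethoxy)ethyl]-5-[(2Z)-4-[(4-methoxyphenyl)methoxy]-2-methylbut-2-en-1-yl]-3-methyloxolan-2-one | COc1ccc(COC/C=C(/C)C[C@H]2OC(=O)[C@](C)(O[Si](C)(C)C(C)(C)C)[C@@H]2[C@@H](O)COC(c2ccccc2)(c2ccccc2)c2ccccc2)cc1 | intermediate
18 | (3R,4S,5R)-3-[(tert-butyldimethylsilyl)oxy]-4-[(1R)-1-[(tert-butyldimethylsilyl)oxy]-2-(triphenylmethoxy)ethyl]-5-[(2Z)-4-[(4-methoxyphenyl)methoxy]-2-methylbut-2-en-1-yl]-3-methyloxolan-2-one | COc1ccc(COC/C=C(/C)C[C@H]2OC(=O)[C@](C)(O[Si](C)(C)C(C)(C)C)[C@@H]2[C@@H](O[Si](C)(C)C(C)(C)C)COC(c2ccccc2)(c2ccccc2)c2ccccc2)cc1 | intermediate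
19 | (3R,4S,5R)-3-[(tert-butyldimethylsilyl)oxy]-4-[(1R)-1-[(tert-butyldimethylsilyl)oxy]-2-(triphenylmethoxy)ethyl]-5-[(2Z)-4-hydroxy-2-methylbut-2-en-1-yl]-3-methyloxolan-2-one | OC/C=C(/C)C[C@H]1OC(=O)[C@](C)(O[Si](C)(C)C(C)(C)C)[C@@H]1[C@@H](O[Si](C)(C)C(C)(C)C)COC(c1ccccc1)(c1ccccc1)c1ccccc1 | intermediate
20 | (3R,4S,5R)-5-[(2Z)-4-bromo-2-methylbut-2-en-1-yl]-3-[(tert-butyldimethylsilyl)oxy]-4-[(1R)-1-[(tert-butyldimethylsilyl)oxy]-2-(triphenylmethoxy)ethyl]-3-methyloxolan-2-one | BrC/C=C(/C)C[C@H]1OC(=O)[C@](C)(O[Si](C)(C)C(C)(C)C)[C@@H]1[C@@H](O[Si](C)(C)C(C)(C)C)COC(c1ccccc1)(c1ccccc1)c1ccccc1 | intermediate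
21 | (3R,4S,5R)-5-[(2Z)-4-(benzenesulfonyl)-2-methylbut-2-en-1-yl]-3-[(tert-butyldimethylsilyl)oxy]-4-[(1R)-1-[(tert-butyldimethylsilyl)oxy]-2-(triphenylmethoxy)ethyl]-3-methyloxolan-2-one | O=S(=O)(c1ccccc1)C/C=C(/C)C[C@H]1OC(=O)[C@](C)(O[Si](C)(C)C(C)(C)C)[C@@H]1[C@@H](O[Si](C)(C)C(C)(C)C)COC(c1ccccc1)(c1ccccc1)c1ccccc1 | intermediate
22 | (3R,4S,5R)-5-[(2Z)-4-(benzenesulfonyl)-2-methylbut-2-en-1-yl]-3-[(tert-butyldimethylsilyl)oxy]-4-[(1R)-1-[(tert-butyldimethylsilyl)oxy]-2-hydroxyethyl]-3-methyloxolan-2-one | O=S(=O)(c1ccccc1)C/C=C(/C)C[C@H]1OC(=O)[C@](C)(O[Si](C)(C)C(C)(C)C)[C@@H]1[C@@H](O[Si](C)(C)C(C)(C)C)CO | intermediate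
23 | (3R,4S,5R)-5-[(2Z)-4-(benzenesulfonyl)-2-methylbut-2-en-1-yl]-3-[(tert-butyldimethylsilyl)oxy]-4-[(1R)-1-[(tert-butyldimethylsilyl)oxy]-2-oxoethyl]-3-methyloxolan-2-one | O=S(=O)(c1ccccc1)C/C=C(/C)C[C@H]1OC(=O)[C@](C)(O[Si](C)(C)C(C)(C)C)[C@@H]1[C@@H](O[Si](C)(C)C(C)(C)C)C=O | intermediate
24 | 2-(triphenylphosphoranylidene)propanal | CC(C=O)=P(c1ccccc1)(c1ccccc1)c1ccccc1 | starting material
25 | (3R,4S,5R)-5-[(2Z)-4-(benzenesulfonyl)-2-methylbut-2-en-1-yl]-3-[(tert-butyldimethylsilyl)oxy]-4-[(1S,2E)-1-[(tert-butyldimethylsilyl)oxy]-3-methyl-4-oxobut-2-en-1-yl]-3-methyloxolan-2-one | O=S(=O)(c1ccccc1)C/C=C(/C)C[C@H]1OC(=O)[C@](C)(O[Si](C)(C)C(C)(C)C)[C@@H]1[C@@H](O[Si](C)(C)C(C)(C)C)/C=C(\C)C=O | intermediate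
26 | (3R,4S,5R)-5-[(2Z)-4-(benzenesulfonyl)-2-methylbut-2-en-1-yl]-3-[(tert-butyldimethylsilyl)oxy]-4-[(1S,2E)-1-[(tert-butyldimethylsilyl)oxy]-4-hydroxy-3-methylbut-2-en-1-yl]-3-methyloxolan-2-one | O=S(=O)(c1ccccc1)C/C=C(/C)C[C@H]1OC(=O)[C@](C)(O[Si](C)(C)C(C)(C)C)[C@@H]1[C@@H](O[Si](C)(C)C(C)(C)C)/C=C(\C)CO | intermediate
27 | (3R,4S,5R)-5-[(2Z)-4-(benzenesulfonyl)-2-methylbut-2-en-1-yl]-4-[(1S,2E)-4-bromo-1-[(tert-butyldimethylsilyl)oxy]-3-methylbut-2-en-1-yl]-3-[(tert-butyldimethylsilyl)oxy]-3-methyloxolan-2-one | O=S(=O)(c1ccccc1)C/C=C(/C)C[C@H]1OC(=O)[C@](C)(O[Si](C)(C)C(C)(C)C)[C@@H]1[C@@H](O[Si](C)(C)C(C)(C)C)/C=C(\C)CBr | intermediate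
28 | (6S,7S,8R,11R)-2-(benzenesulfonyl)-6,11-bis[(tert-butyldimethylsilyl)oxy]germacra-1(10)Z,4E-dien-12,8-olide, mixture of C2 epimers | CC(C)(C)[Si](C)(C)O[C@H]1/C=C(\C)CC(S(=O)(=O)c3ccccc3)/C=C(/C)C[C@H]2OC(=O)[C@](C)(O[Si](C)(C)C(C)(C)C)[C@H]12 | intermediate
29 | (6S,7S,8R,11R)-6,11-bis[(tert-butyldimethylsilyl)oxy]germacra-1(10)Z,4E-dien-12,8-olide | CC(C)(C)[Si](C)(C)O[C@H]1/C=C(\C)CC/C=C(/C)C[C@H]2OC(=O)[C@](C)(O[Si](C)(C)C(C)(C)C)[C@H]12 | intermediate
30 | (6S,7R,8R,11R)-6,11-dihydroxygermacra-1(10)Z,4E-dien-12,8-olide | O[C@H]1/C=C(\C)CC/C=C(/C)C[C@H]2OC(=O)[C@](C)(O)[C@H]12 | intermediate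
31 | angelic acid, (2Z)-2-methylbut-2-enoic acid | C/C=C(/C)C(=O)O | starting material
32 | angelic anhydride, (2Z)-2-methylbut-2-enoic anhydride | C/C=C(/C)C(=O)OC(=O)/C(C)=C\C | intermediate
33 | (6S,7S,8R,11R)-6,11-bis{[(2Z)-2-methylbut-2-enoyl]oxy}germacra-1(10)Z,4E-dien-12,8-olide | C/C=C(/C)C(=O)O[C@H]1/C=C(\C)CC/C=C(/C)C[C@H]2OC(=O)[C@](C)(OC(=O)/C(C)=C\C)[C@H]12 | target

## Step count and least certain steps

Total: 26 steps. Longest linear sequence: 23 steps (steps 1–8, 11–24 and 26, from nerol); steps 9–10 and 25 are side branches.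

**Step 12 (key step).** The likely failures are poor facial selectivity at C11 if the bulky silyloxy group chelates lithium weakly and the enolate geometry is not uniform, and slow closure of the fully substituted enolate, which gives time for silyl migration or for the C6 alkoxide to shift the lactone. The fallback keeps the C7–C11 disconnection but sets C11 afterwards. It sets out from 12. Esterification with (tert-butyldimethylsilyloxy)acetic acid (DCC, DMAP) gives the glycolate ester F1. LiN(SiMe3)2 closes the less hindered enolate onto C7 to the hydroxy lactone F2, with either configuration at C11. TBSOTf and 2,6-lutidine give the bis-silyl ether F3. LDA and iodomethane at −78 °C then methylate the lactone enolate on the face away from the C7 branch, which is the required 11R arrangement, and the route is rejoined at 18.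

**Step 22.** The likely failure is intermolecular alkylation and oligomerisation, because a ten-membered ring with a trans-fused lactone is strained; elimination or SN2′ at the allylic bromide is also possible. The fallback replaces the SN2 electrophile by a π-allyl complex. It sets out from 26. Methyl chloroformate and pyridine give the allylic carbonate F4. Pd(PPh3)4 (zerovalent palladium) in THF at high dilution ionises the carbonate, the released methoxide deprotonates the sulfone, and attack at the less hindered C3 terminus (Tsuji–Trost alkylation) closes the ring, rejoining the route at 28.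

**Step 23.** The likely failure is loss of the alkene position or of the Z geometry at C1=C10 while the allyl anion is protonated; partial reduction of the lactone is also possible. The fallback changes the mechanism from dissolving-metal electron transfer to transition-metal hydride substitution. Pd(PPh3)4 with NaBH4 in THF/i-PrOH at 0 °C ionises the allylic sulfone and delivers hydride to the less substituted allyl terminus. It sets out from 28 and comes back at 29; no new compound is made on the way (F0).

**Step 24.** The likely failure is migration of the lactone to O6 (12,6-olide) once O6 is freed under fluoride; slow cleavage of the tertiary silyl ether lengthens that exposure. The fallback unveils and acylates the two oxygens one after the other, so that O6 is never free beside an alkoxide-forming reagent. It sets out from 29. HF·pyridine in THF/pyridine removes only the secondary silyl ether to give the 6-alcohol F5. The mixed anhydride of 31 with 2,4,6-trichlorobenzoyl chloride (Et3N, toluene, 80 °C, no DMAP) gives the 6-angelate F6. Bu4NF/AcOH then frees the tertiary alcohol F7. LiN(SiMe3)2 and 32 acylate it, and the route is rejoined at 33.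

**Step 26.** The likely failures are incomplete acylation of the tertiary C11 hydroxyl, isomerisation of angelate to tiglate, and lactone migration through the C6 alkoxide. The fallback builds the Z alkenes after acylation. It sets out from 30. 2-(Diphenoxyphosphoryl)propanoic acid with DCC and DMAP, harmless here because no alkene is present yet, gives the bis(phosphonopropanoate) F8. NaH and acetaldehyde in THF at −78 °C then form both angelates by Z-selective Horner–Wadsworth–Emmons olefination, rejoining the route at 33.

## Further compounds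

F1 | step 12 | (1R,3Z)-5-[(4-methoxyphenyl)methoxy]-3-methyl-1-[(2R,3S)-3-[(triphenylmethoxy)methyl]oxiran-2-yl]pent-3-en-1-yl 2-[(tert-butyldimethylsilyl)oxy]acetate | CC(C)(C)[Si](C)(C)OCC(=O)O[C@H](C/C(C)=C\COCc1ccc(OC)cc1)[C@H]1O[C@H]1COC(c1ccccc1)(c1ccccc1)c1ccccc1
F2 | step 12 | (4R,5R)-3-[(tert-butyldimethylsilyl)oxy]-4-[(1R)-1-hydroxy-2-(triphenylmethoxy)ethyl]-5-[(2Z)-4-[(4-methoxyphenyl)methoxy]-2-methylbut-2-en-1-yl]oxolan-2-one, C3 epimers | COc1ccc(COC/C=C(/C)C[C@H]2OC(=O)C(O[Si](C)(C)C(C)(C)C)[C@@H]2[C@@H](O)COC(c2ccccc2)(c2ccccc2)c2ccccc2)cc1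
F3 | step 12 | (4S,5R)-3-[(tert-butyldimethylsilyl)oxy]-4-[(1R)-1-[(tert-butyldimethylsilyl)oxy]-2-(triphenylmethoxy)ethyl]-5-[(2Z)-4-[(4-methoxyphenyl)methoxy]-2-methylbut-2-en-1-yl]oxolan-2-one, C3 epimers | COc1ccc(COC/C=C(/C)C[C@H]2OC(=O)C(O[Si](C)(C)C(C)(C)C)[C@@H]2[C@@H](O[Si](C)(C)C(C)(C)C)COC(c2ccccc2)(c2ccccc2)c2ccccc2)cc1
F4 | step 22 | (2E,4S)-4-[(2R,3S,4R)-2-[(2Z)-4-(benzenesulfonyl)-2-methylbut-2-en-1-yl]-4-[(tert-butyldimethylsilyl)oxy]-4-methyl-5-oxooxolan-3-yl]-4-[(tert-butyldimethylsilyl)oxy]-2-methylbut-2-en-1-yl methyl carbonate | O=S(=O)(c1ccccc1)C/C=C(/C)C[C@H]1OC(=O)[C@](C)(O[Si](C)(C)C(C)(C)C)[C@@H]1[C@@H](O[Si](C)(C)C(C)(C)C)/C=C(\C)COC(=O)OC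
F0 | step 23 | none | none
F5 | step 24 | (6S,7R,8R,11R)-11-[(tert-butyldimethylsilyl)oxy]-6-hydroxygermacra-1(10)Z,4E-dien-12,8-olide | O[C@H]1/C=C(\C)CC/C=C(/C)C[C@H]2OC(=O)[C@](C)(O[Si](C)(C)C(C)(C)C)[C@H]12
F6 | step 24 | (6S,7S,8R,11R)-11-[(tert-butyldimethylsilyl)oxy]-6-{[(2Z)-2-methylbut-2-enoyl]oxy}germacra-1(10)Z,4E-dien-12,8-olide | C/C=C(/C)C(=O)O[C@H]1/C=C(\C)CC/C=C(/C)C[C@H]2OC(=O)[C@](C)(O[Si](C)(C)C(C)(C)C)[C@H]12
F7 | step 24 | (6S,7S,8R,11R)-11-hydroxy-6-{[(2Z)-2-methylbut-2-enoyl]oxy}germacra-1(10)Z,4E-dien-12,8-olide | C/C=C(/C)C(=O)O[C@H]1/C=C(\C)CC/C=C(/C)C[C@H]2OC(=O)[C@](C)(O)[C@H]12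
F8 | step 26 | (6S,7S,8R,11R)-6,11-bis{[2-(diphenoxyphosphoryl)propanoyl]oxy}germacra-1(10)Z,4E-dien-12,8-olide | CC(C(=O)O[C@H]1/C=C(\C)CC/C=C(/C)C[C@H]2OC(=O)[C@](C)(OC(=O)C(C)P(=O)(Oc3ccccc3)Oc3ccccc3)[C@H]12)P(=O)(Oc1ccccc1)Oc1ccccc1
A1 | alternative 1 | (2E,6Z)-9-[(tert-butyldimethylsilyl)oxy]-10-ethenyl-3,7-dimethylcyclodeca-2,6-dien-1-ol, configured at C1, C9 and C10 as C6, C8 and C7 of the target | O[C@H]1/C=C(\C)CC/C=C(/C)C[C@@H](O[Si](C)(C)C(C)(C)C)[C@@H]1C=C
A2 | alternative 1 | (3E,7Z,11E)-10-[(tert-butyldimethylsilyl)oxy]-4,8-dimethyl-1-oxacyclotrideca-3,7,11-triene, C10 configured as C8 of the target | C1/C=C(\C)CC/C=C(/C)C[C@@H](O[Si](C)(C)C(C)(C)C)/C=C/CO1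
A3 | alternative 2 | (6S,7S,8R,11R)-6,11-bis[(tert-butyldimethylsilyl)oxy]germacra-1(10)Z,4E-dien-12,8-olide (identical with 29) | CC(C)(C)[Si](C)(C)O[C@H]1/C=C(\C)CC/C=C(/C)C[C@H]2OC(=O)[C@](C)(O[Si](C)(C)C(C)(C)C)[C@H]12
A4 | alternative 2 | (3R,4S,5R)-3-[(tert-butyldimethylsilyl)oxy]-4-[(1R,2E)-1-[(tert-butyldimethylsilyl)oxy]-3-iodobut-2-en-1-yl]-3-methyl-5-[(2Z)-2-methylpenta-2,4-dien-1-yl]oxolan-2-one | C=C/C=C(/C)C[C@H]1OC(=O)[C@](C)(O[Si](C)(C)C(C)(C)C)[C@@H]1[C@@H](O[Si](C)(C)C(C)(C)C)/C=C(\C)I
A5 | alternative 3 | tert-butyl 2-[(3E,7Z)-2-[(tert-butyldimethylsilyl)oxy]-10-hydroxy-4,8-dimethylcyclodeca-3,7-dien-1-yl]acetate, configured at C1, C2 and C10 as C7, C6 and C8 of the target | CC(C)(C)[Si](C)(C)O[C@H]1/C=C(\C)CC/C=C(/C)C[C@@H](O)[C@@H]1CC(=O)OC(C)(C)C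
A6 | alternative 3 | tert-butyl (5E)-4-[(tert-butyldimethylsilyl)oxy]-3-formyl-6,10-dimethyl-9-(4,4,5,5-tetramethyl-1,3,2-dioxaborolan-2-yl)undeca-5,10-dienoate, C3 and C4 configured as C7 and C6 of the target | O=C[C@H](CC(=O)OC(C)(C)C)[C@@H](O[Si](C)(C)C(C)(C)C)/C=C(\C)CCC(B1OC(C)(C)C(C)(C)O1)C(C)=C
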